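**Retrosynthetic overview**
- Enabling feature: the C9 ketone. Its α-carbon C10 is the quaternary fusion atom of ring A (C1–C5, C10), and C9 lies 1,6 to the bridgehead alkene C8=C14 of the ten-membered ring (C5–C6–C7–C8–C14–C13–C12–C11–C9–C10). One carbonyl therefore carries both an oxy-Cope retron and an enolate-alkylation retron.
- Late stage: the C15 ketone comes from allylic C–H oxidation of the skipped diene of ring D (C8, C14, C13, C16, C15); the C7 acetate comes from Mitsunobu inversion.
- Key disconnections, one operation: C1–C10 (ring A, enolate C-alkylation by a C1 chloride) and C12–C13/C8–C9 ([3,3] ring expansion). They lead back to spiro vinyl carbinol 13, in which C5–C10 are still the six-membered ring of carvone (a temporary ring).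
- 13 from (S)-carvone: C7–O by Criegee rearrangement, C4–C5 by decarboxylative Giese addition, ring D by formylation, allylation and intramolecular Wittig reaction, C11–C12 by vinyl addition.
- Ring order: carvone ring (bought), ring D (step 7), ten-membered ring (step 9, ring expansion), ring A (step 9, last). Stereo relay: C7 (bought) → C5 → C8 → C9 → C13 and C10; C7 is inverted at the end.

Key step: step 9

Remark 1: atom numbers are those of the 8,9-seco-ent-kaurane skeleton (C18 and C19 on C4, C20 on C10, C17 on C16).
Remark 2 (assumption): 6 and 9 are taken as catalogue chemicals.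

Step 1
Reactants: 1 (S)-(+)-carvone
Product: 3 (1S)-4-methyl-5-oxocyclohex-3-en-1-yl acetate, via methoxy hydroperoxide 2 (not isolated)
Conditions: O3, CH2Cl2/MeOH, −78 °C; then Ac2O, Et3N, DMAP (cat.), 0 °C to rt
Reagents that add atoms: ozone O=[O+][O-]; methanol CO
Why: Ozonolysis of the electron-rich isopropenyl group in methanol gives the α-methoxy hydroperoxide, and O-acetylation triggers the Criegee rearrangement, in which the ring carbon migrates to oxygen with retention, so the carvone stereocentre becomes C7–OAc (the acetyl group is the former isopropenyl C–CH3).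

Step 2
Reactants: 3 (1S)-4-methyl-5-oxocyclohex-3-en-1-yl acetate
Product: 4 (5S)-5-hydroxy-2-methylcyclohex-2-en-1-one
Conditions: K2CO3 (0.1 equiv), MeOH, 0 °C, short reaction time
Reagents that add atoms: none
Why: Base-catalysed transesterification should remove the acetate at 0 °C before the α′-enolate can expel the β-oxygen (E1cB path to the phenol); the stereocentre is untouched.

Step 3
Reactants: 4 (5S)-5-hydroxy-2-methylcyclohex-2-en-1-one
Product: 5 (5S)-5-(tert-butyldimethylsilyloxy)-2-methylcyclohex-2-en-1-one
Conditions: t-BuMe2SiCl, imidazole, CH2Cl2, rt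
Reagents that add atoms: tert-butyldimethylsilyl chloride CC(C)(C)[Si](C)(C)Cl
Why: Standard silylation of a secondary alcohol; the bulky silyl ether then serves as the stereodirecting group for C5, C8 and C9.

Step 4
Reactants: 5 (5S)-5-(tert-butyldimethylsilyloxy)-2-methylcyclohex-2-en-1-one; 6 5-chloro-2,2-dimethylpentanoic acid
Product: 7 (2R,3S,5S)-5-(tert-butyldimethylsilyloxy)-3-(5-chloro-2-methylpentan-2-yl)-2-methylcyclohexan-1-one
Conditions: [Ir(dF(CF3)ppy)2(dtbbpy)]PF6 (1 mol %), K2HPO4, DMF, blue LEDs, rt
Reagents that add atoms: none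
Why: Photoredox decarboxylative Giese reaction: the tertiary radical Cl(CH2)3CMe2• should add to the β-carbon C5 of the cyclohexenone by axial attack anti to the C7 silyloxy group (3,5-trans), and reduction and protonation of the α-keto radical leave C10 as the equatorial methyl epimer (either C10 epimer serves, since this centre is re-made in step 9).

Step 5
Reactants: 7 (2R,3S,5S)-5-(tert-butyldimethylsilyloxy)-3-(5-chloro-2-methylpentan-2-yl)-2-methylcyclohexan-1-one
Product: 8 (2R,3S,5S,6Z)-5-(tert-butyldimethylsilyloxy)-3-(5-chloro-2-methylpentan-2-yl)-6-(hydroxymethylidene)-2-methylcyclohexan-1-one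
Conditions: LiN(i-Pr)2, THF, −78 °C; CF3CH2OCHO, −78 °C; then 1 M HCl
Reagents that add atoms: 2,2,2-trifluoroethyl formate O=COCC(F)(F)F
Why: Kinetic deprotonation should take the less hindered C8 methylene (not the C10 methine), and Claisen-type C-formylation with the activated formate gives the chelated (Z)-hydroxymethylene ketone, while −78 °C keeps the β-silyloxy enolate from eliminating.

Step 6
Reactants: 8 (Z)-hydroxymethylene ketone; 9 3-bromo-2-(bromomethyl)prop-1-ene
Product: 10 1-[2-(bromomethyl)prop-2-en-1-yl]-6-(tert-butyldimethylsilyloxy)-4-(5-chloro-2-methylpentan-2-yl)-3-methyl-2-oxocyclohexane-1-carbaldehyde (allyl arm trans to the silyloxy group)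
Conditions: K2CO3, 9 (3 equiv), acetone, 0 °C to rt
Reagents that add atoms: none
Why: C-Alkylation of the β-keto aldehyde enolate by the allylic bromide creates the quaternary C8; the axial C7 silyloxy group shields one face, so the C15 arm should enter trans to it (cis to the C5 side chain), and any O-allyl enol ether converges to the same product by Claisen rearrangement.

Step 7
Reactants: 10 α-formyl ketone with the 2-(bromomethyl)allyl arm
Product: 12 10-(tert-butyldimethylsilyloxy)-8-(5-chloro-2-methylpentan-2-yl)-7-methyl-3-methylidenespiro[4.5]dec-1-en-6-one, via allylphosphonium bromide 11 (not isolated)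
Conditions: PPh3, MeCN, rt; then KN(SiMe3)2 (1.0 equiv), THF, −78 to 0 °C
Reagents that add atoms: none
Why: Intramolecular Wittig olefination: the allylic phosphonium ylide should close the five-membered ring D onto the non-enolizable neopentyl aldehyde (C13=C14) and give the transoid 3-methylenecyclopentene directly; the ylide forms well before the ketone is enolized, and C8 is not affected.

Step 8
Reactants: 12 spiro dienone
Product: 13 10-(tert-butyldimethylsilyloxy)-8-(5-chloro-2-methylpentan-2-yl)-6-ethenyl-7-methyl-3-methylidenespiro[4.5]dec-1-en-6-ol (vinyl trans to the silyloxy group and to the C14 arm)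
Conditions: CH2=CHMgBr, LaCl3·2LiCl (30 mol %), THF, 0 °C; then H2O
Reagents that add atoms: vinylmagnesium bromide C=C[Mg]Br
Why: Lanthanide-assisted Grignard 1,2-addition suppresses enolization of the hindered ketone; the axial C7 silyloxy group blocks axial attack, so vinyl should enter equatorially, trans to the C14 arm (the trans-diequatorial array wanted for step 9; the C9 epimer would rearrange to the same product through a boat).

Step 9
Reactants: 13 spiro vinyl carbinol
Product: 15 tricyclic silyl ether (5R,7S,10R,13S), via ring-expanded chloro ketone 14 (not isolated)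
Conditions: KN(SiMe3)2 (1.2 equiv), 18-crown-6 (1.5 equiv), THF (0.01 M), 0 °C to rt; then 55 °C
Reagents that add atoms: none
Why: The base turns 13 into the naked tertiary alkoxide, which should undergo the anionic oxy-Cope rearrangement through a chair (vinyl and C14 trans-diequatorial): C12–C13 forms, C8–C9 breaks, and the six-membered carvone ring is expanded by four atoms to the ten-membered ring with the bridgehead alkene C8=C14 and a C9 enolate; the closest known reaction type is the tandem anionic oxy-Cope ring expansion/enolate alkylation of 1,2-dialkenylcyclohexanols. C13 is set by chirality transfer from the spiro centre C8, because the suprafacial [3,3] shift must form the new bond on the face of the cyclopentene from which C9 departs. The HN(SiMe3)2 set free in the deprotonation carries the proton between the kinetic C11 enolate, ketone 14 and the C10 enolate, and on warming ring A is closed by a 6-exo-tet C-alkylation (enolate double bond exocyclic to the new ring) with loss of chloride. C10 is set by the tether on C5 together with A(1,3) strain: H5 lies in the enolate plane and C6 stands anti to the incoming C1, so the C20 methyl ends up anti to H5 (trans ring fusion). The step needs C- over O-alkylation and C10 over C11; O- or C11-attack would have to close eight-membered rings, which secures both.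

Step 10
Reactants: 15 tricyclic silyl ether
Product: 16 (5R,7S,10R,13S)-7-hydroxy tricyclic dienone precursor (7-epi alcohol)
Conditions: Bu4NF, THF, 0 °C to rt
Reagents that add atoms: none
Why: Fluoride cleavage of the silyl ether; no stereocentre changes.

Step 11
Reactants: 16 7-epi alcohol
Product: 17 (5R,7R,10R,13S)-7-acetate (target without the C15 ketone)
Conditions: PPh3, i-PrO2C–N=N–CO2i-Pr, AcOH, toluene, 0 °C to rt
Reagents that add atoms: acetic acid CC(O)=O
Why: Mitsunobu esterification: the alkoxyphosphonium ion of the allylic C7 alcohol should be displaced by acetate with inversion (SN2), which turns the relay centre (7S) into the required 7R acetate.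

Step 12
Reactants: 17 7R acetate
Product: 18 (5R,7R,10R,13S,15R)-15-hydroxy acetate
Conditions: SeO2 (0.5 equiv), t-BuOOH, CH2Cl2, rt
Reagents that add atoms: tert-butyl hydroperoxide CC(C)(C)OO; selenium dioxide O=[Se]=O
Why: Allylic hydroxylation by SeO2 (ene reaction, then [2,3] shift): C15 is the only ring CH2 at the more substituted end of C8=C14 and the CH2 (not the C13 methine) next to C16=C17, so both alkenes should direct oxygen to C15; the reagent is expected on the face of ring D anti to C12, and either C15 epimer serves.

Step 13
Reactants: 18 15-hydroxy acetate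
Product: 19 target CNP0421845.1
Conditions: Dess–Martin periodinane, CH2Cl2, 0 °C
Reagents that add atoms: none
Why: Dess–Martin oxidation of the doubly allylic alcohol gives the cross-conjugated dienone under non-basic conditions, so C13 and the other stereocentres are not touched.

**Compound list**
1 | (S)-(+)-carvone, (5S)-2-methyl-5-(prop-1-en-2-yl)cyclohex-2-en-1-one | CC1=CC[C@H](C(C)=C)CC1=O | starting material
2 | (5S)-5-(1-hydroperoxy-1-methoxyethyl)-2-methylcyclohex-2-en-1-one (both epimers at the peroxyacetal carbon) | CC1=CC[C@H](C(C)(OC)OO)CC1=O | intermediate (not isolated)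
3 | (1S)-4-methyl-5-oxocyclohex-3-en-1-yl acetate | CC1=CC[C@H](OC(C)=O)CC1=O | intermediate
4 | (5S)-5-hydroxy-2-methylcyclohex-2-en-1-one | CC1=CC[C@H](O)CC1=O | intermediate
5 | (5S)-5-(tert-butyldimethylsilyloxy)-2-methylcyclohex-2-en-1-one | CC1=CC[C@H](O[Si](C)(C)C(C)(C)C)CC1=O | intermediate
6 | 5-chloro-2,2-dimethylpentanoic acid | OC(=O)C(C)(C)CCCCl | starting material
7 | (2R,3S,5S)-5-(tert-butyldimethylsilyloxy)-3-(5-chloro-2-methylpentan-2-yl)-2-methylcyclohexan-1-one | O=C1[C@H](C)[C@@H](C(C)(C)CCCCl)C[C@H](O[Si](C)(C)C(C)(C)C)C1 | intermediate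
8 | (2R,3S,5S,6Z)-5-(tert-butyldimethylsilyloxy)-3-(5-chloro-2-methylpentan-2-yl)-6-(hydroxymethylidene)-2-methylcyclohexan-1-one | O=C1[C@H](C)[C@@H](C(C)(C)CCCCl)C[C@H](O[Si](C)(C)C(C)(C)C)/C1=C/O | intermediate
9 | 3-bromo-2-(bromomethyl)prop-1-ene | C=C(CBr)CBr | starting material
10 | 1-[2-(bromomethyl)prop-2-en-1-yl]-6-(tert-butyldimethylsilyloxy)-4-(5-chloro-2-methylpentan-2-yl)-3-methyl-2-oxocyclohexane-1-carbaldehyde, allyl arm trans to OSi and cis to the side chain | O=C1[C@H](C)[C@@H](C(C)(C)CCCCl)C[C@H](O[Si](C)(C)C(C)(C)C)[C@@]1(C=O)CC(=C)CBr | intermediate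
11 | allyltriphenylphosphonium bromide derived from 10 | O=C1[C@H](C)[C@@H](C(C)(C)CCCCl)C[C@H](O[Si](C)(C)C(C)(C)C)[C@@]1(C=O)CC(=C)C[P+](c1ccccc1)(c1ccccc1)c1ccccc1.[Br-] | intermediate (not isolated)
12 | 10-(tert-butyldimethylsilyloxy)-8-(5-chloro-2-methylpentan-2-yl)-7-methyl-3-methylidenespiro[4.5]dec-1-en-6-one, ring CH2 (C15) trans to OSi | O=C1[C@H](C)[C@@H](C(C)(C)CCCCl)C[C@H](O[Si](C)(C)C(C)(C)C)[C@]12C=CC(=C)C2 | intermediate
13 | 6-ethenyl-6-hydroxy derivative of 12, vinyl trans to OSi and to the C14 arm | O[C@]1(C=C)[C@H](C)[C@@H](C(C)(C)CCCCl)C[C@H](O[Si](C)(C)C(C)(C)C)[C@]12C=CC(=C)C2 | intermediate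
14 | (5S,7S,10R,13S) ring-expanded chloro ketone: ten-membered 9-ketone bridged by ring D, 8(14)-ene, 16-methylidene, 7-OSi, 5-(5-chloro-2-methylpentan-2-yl), 10-methyl | C=C1CC2=C[C@@H]1CCC(=O)[C@H](C)[C@@H](C(C)(C)CCCCl)C[C@@H]2O[Si](C)(C)C(C)(C)C | intermediate (not isolated)
15 | (5R,7S,10R,13S) tricyclic silyl ether: target skeleton with 7-epi OSi and C15H2 | C=C1CC2=C[C@@H]1CCC(=O)[C@]1(C)CCCC(C)(C)[C@H]1C[C@@H]2O[Si](C)(C)C(C)(C)C | intermediate
16 | (5R,7S,10R,13S) 7-epi alcohol | C=C1CC2=C[C@@H]1CCC(=O)[C@]1(C)CCCC(C)(C)[C@H]1C[C@@H]2O | intermediate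
17 | (5R,7R,10R,13S) 7-acetate with C15H2 | C=C1CC2=C[C@@H]1CCC(=O)[C@]1(C)CCCC(C)(C)[C@H]1C[C@H]2OC(C)=O | intermediate
18 | (5R,7R,10R,13S,15R) 15-hydroxy 7-acetate | C=C1[C@@H](O)C2=C[C@@H]1CCC(=O)[C@]1(C)CCCC(C)(C)[C@H]1C[C@H]2OC(C)=O | intermediate
19 | CNP0421845.1, (5R,7R,10R,13S)-7-acetoxy-8,9-seco-kaura-8(14),16-diene-9,15-dione | C=C1C(=O)C2=C[C@@H]1CCC(=O)[C@]1(C)CCCC(C)(C)[C@H]1C[C@H]2OC(C)=O | target

**Step count and risks**
Total steps: 13. Longest linear sequence: 13 steps (from 1; 6 and 9 are bought).

Steps most likely to fail: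

Step 9. In the aprotic medium, proton transfer from the hindered C10–H to the kinetic C11 enolate may be too slow, so the Cope enolate would only be protonated on work-up and ring A would not close. Reversible silyl migration from O7 to the C9 alkoxide may also slow the rearrangement. The fallback gives up the cascade for a stop-and-go sequence that sets out from 13 and comes back at 15. 13 is rearranged alone with KH and 18-crown-6 in THF at 0 °C and quenched cold with NH4Cl, which should give the ring-expanded chloro ketone 14 as an isolated compound. NaI in acetone (Finkelstein exchange) then gives the ring-expanded iodo ketone F1. KOt-Bu in t-BuOH/THF at rt closes ring A under protic, fully equilibrating conditions, in which t-BuOH carries the proton between C11 and C10 and only the C10 enolate can cyclize.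

Step 11. The activated allylic alcohol may ionize, with capture of acetate at C14 (SN2′) or elimination, in place of clean inversion at C7. The fallback sets out from 16 and comes back at 17 by oxidation and reagent-controlled reduction. Dess–Martin periodinane should give the 7-oxo enone F2 (ketone conjugated with C8=C14). 1,2-Reduction with (S)-2-methyl-CBS-oxazaborolidine and catecholborane (toluene, −78 °C) treats the alkenyl carbon C8 as the large group, while the α-quaternary C9 ketone reacts far more slowly, and should give the (7R)-alcohol F3. Ac2O, pyridine and DMAP then give 17.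

Step 8. The Grignard reagent may enolize the α-branched, neopentyl-type ketone, or the addition may stall for steric reasons. The fallback sets out from 12 and comes back at 13 through an alkyne. The slimmer and less basic HC≡CMgBr (THF, 0 °C to rt) should add to give the ethynyl carbinol F4. Semi-hydrogenation of the terminal alkyne (H2, Pd/CaCO3 poisoned with Pb(OAc)2, quinoline, EtOAc) then gives 13.

**Further compounds**
F1 | step 9 | ring-expanded iodo ketone (iodide analogue of 14) | C=C1CC2=C[C@@H]1CCC(=O)[C@H](C)[C@@H](C(C)(C)CCCI)C[C@@H]2O[Si](C)(C)C(C)(C)C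
F2 | step 11 | 7-oxo enone (5R,10R,13S) | C=C1CC2=C[C@@H]1CCC(=O)[C@]1(C)CCCC(C)(C)[C@H]1CC2=O
F3 | step 11 | (5R,7R,10R,13S)-alcohol | C=C1CC2=C[C@@H]1CCC(=O)[C@]1(C)CCCC(C)(C)[C@H]1C[C@H]2O
F4 | step 8 | ethynyl carbinol (ethynyl analogue of 13) | O[C@]1(C#C)[C@H](C)[C@@H](C(C)(C)CCCCl)C[C@H](O[Si](C)(C)C(C)(C)C)[C@]12C=CC(=C)C2
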